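**Retrosynthetic overview**

1. The methylene bridge is cut at the CH2–C6 bond of the cyclohexadienone ring. This gives the chromene Mannich base 9 and the (R)-acyl-triketone 13, two unprotected halves of similar size that are joined by an ortho-quinone methide Michael reaction.
2. Enabling feature: on the benzopyran ring the 7-OH is ortho to the C8 aminomethyl carbon, so C7–O/C8–CH2 can collapse to an ortho-quinone methide. On the cyclohexadienone ring C6 is the only unsubstituted carbon and lies between C1=O and C5–OH, which makes it a soft vinylogous-acid carbon nucleophile.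
3. Chromene 8 comes from the 4-O-(1,1-dimethylpropargyl) ether of phlorisobutyrophenone (from phloroglucinol). A Claisen/oxa-6π sequence closes the pyran ring, with the 2,6-OH groups capped as acetates to fix the regiochemistry.
4. Triketone 13 comes from racemic 12 by chiral SFC. Compound 12 comes from dearomatising C-prenylation of acyl-methylphloroglucinol 11, which converts the second benzene ring into the cyclohexadienone ring and creates the quaternary centre.
5. Order of ring events: pyran ring (step 4), cyclohexadienone ring by dearomatisation (step 7), union of the halves (step 9).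

Key step: step 9

Remark: the β-triketone ring is written throughout in the enol tautomer of the target SMILES; CIP analysis of that drawing gives (R) at the quaternary carbon, and tautomerism does not touch this centre.

**Route**

Step 1
Reactants: 1 phloroglucinol (benzene-1,3,5-triol)
Product: 2 2-methyl-1-(2,4,6-trihydroxyphenyl)propan-1-one (phlorisobutyrophenone)
Conditions: i-PrCOCl (1.0 equiv), AlCl3 (3 equiv), PhNO2–CH2Cl2, 0 °C → rt; ice/aq HCl
Reagents that add atoms: isobutyryl chloride, CC(C)C(Cl)=O
Why: Friedel–Crafts C-acylation of the threefold-symmetric triphenol can give only one regioisomer, and the chelated aryl ketone formed is deactivated towards a second acylation.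

Step 2
Reactants: 2 2-methyl-1-(2,4,6-trihydroxyphenyl)propan-1-one
Product: 3 1-{2,6-dihydroxy-4-[(2-methylbut-3-yn-2-yl)oxy]phenyl}-2-methylpropan-1-one
Conditions: 3-chloro-3-methylbut-1-yne (1.2 equiv), DBU (1.3 equiv), CuCl2·2H2O (1 mol%), MeCN, −5 → 0 °C
Reagents that add atoms: 3-chloro-3-methylbut-1-yne, CC(C)(Cl)C#C
Why: Copper-catalysed propargylic O-alkylation of a phenol should occur at the 4-OH, which is para to the ketone, the most acidic and the only hydroxyl not chelated to the carbonyl, so that one equivalent of amidine base selects it.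

Step 3
Reactants: 3 1-{2,6-dihydroxy-4-[(2-methylbut-3-yn-2-yl)oxy]phenyl}-2-methylpropan-1-one
Product: 4 2-(2-methylpropanoyl)-5-[(2-methylbut-3-yn-2-yl)oxy]-1,3-phenylene diacetate
Conditions: Ac2O (3 equiv), pyridine, DMAP (5 mol%), 0 °C → rt
Reagents that add atoms: acetic anhydride, CC(=O)OC(C)=O
Why: DMAP-catalysed O-acetylation caps the two chelated phenols so that, after the rearrangement of the next step, only the oxygen para to the ketone carries a free OH and can close the pyran ring.

Step 4
Reactants: 4 2-(2-methylpropanoyl)-5-[(2-methylbut-3-yn-2-yl)oxy]-1,3-phenylene diacetate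
Product: 8 1-(5,7-dihydroxy-2,2-dimethyl-2H-chromen-6-yl)-2-methylpropan-1-one, via allenylphenol diacetate 5 (not isolated), via dienone diacetate 6 (not isolated), via chromene diacetate 7 (not isolated)
Conditions: o-xylene, 140 °C, Ar; then NH3 (7 M in MeOH), 0 °C → rt
Reagents that add atoms: none
Why: Aromatic propargyl Claisen rearrangement to either of the two equivalent ortho positions, tautomerisation, 1,5-hydrogen shift and oxa-6π electrocyclisation should close the 2,2-dimethylpyran ring on the former ether oxygen (the only free OH at that stage), and ammonolysis of the two aryl acetates then frees the 5- and 7-OH.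

Step 5
Reactants: 8 1-(5,7-dihydroxy-2,2-dimethyl-2H-chromen-6-yl)-2-methylpropan-1-one
Product: 9 1-{8-[(dimethylamino)methyl]-5,7-dihydroxy-2,2-dimethyl-2H-chromen-6-yl}-2-methylpropan-1-one
Conditions: Me2N=CH2+ I− (1.1 equiv), Et3N (1.1 equiv), CH2Cl2, 0 °C → rt
Reagents that add atoms: Eschenmoser's salt (N,N-dimethylmethaniminium iodide), C=[N+](C)C.[I-]
Why: Phenol Mannich aminomethylation with a preformed iminium salt can occur only at C8, the single unsubstituted ring carbon (ortho to the 7-OH and para to the 5-OH), and the absence of free formaldehyde avoids premature diarylmethane formation.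

Step 6
Reactants: 10 2-methylbenzene-1,3,5-triol (2-methylphloroglucinol)
Product: 11 2-methyl-1-(2,4,6-trihydroxy-3-methylphenyl)propan-1-one
Conditions: i-PrCOCl (1.0 equiv), AlCl3 (3 equiv), PhNO2–CH2Cl2, 0 °C → rt; ice/aq HCl
Reagents that add atoms: isobutyryl chloride, CC(C)C(Cl)=O
Why: Friedel–Crafts C-acylation, in which the two free ring positions are equivalent by symmetry so that a single mono-acyl product is expected.

Step 7
Reactants: 11 2-methyl-1-(2,4,6-trihydroxy-3-methylphenyl)propan-1-one
Product: 12 rac-3,5-dihydroxy-4-methyl-4-(3-methylbut-2-en-1-yl)-2-(2-methylpropanoyl)cyclohexa-2,5-dien-1-one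
Conditions: prenyl bromide (1.1 equiv), NaOMe (2.2 equiv), MeOH, 0 °C → rt; aq HCl
Reagents that add atoms: prenyl bromide (1-bromo-3-methylbut-2-ene), CC(C)=CCBr
Why: Alkylative dearomatisation of an acylphloroglucinol, in which C-alkylation of the phenolate at the methyl-bearing carbon between two oxygens gives a non-aromatisable acyl-β-triketone that is deprotonated at once and so resists further alkylation; the quaternary stereocentre is created here without control, as the racemate.

Step 8
Reactants: 12 rac-3,5-dihydroxy-4-methyl-4-(3-methylbut-2-en-1-yl)-2-(2-methylpropanoyl)cyclohexa-2,5-dien-1-one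
Product: 13 (4R)-3,5-dihydroxy-4-methyl-4-(3-methylbut-2-en-1-yl)-2-(2-methylpropanoyl)cyclohexa-2,5-dien-1-one
Conditions: preparative SFC, amylose tris(3,5-dimethylphenylcarbamate) stationary phase, CO2/MeOH (0.1% HCO2H), 35 °C
Reagents that add atoms: none
Why: Resolution by preparative enantioselective chromatography separates the two antipodes of the acidic triketone on a polysaccharide chiral stationary phase, the (4R)-antipode (to be assigned by ECD or X-ray before use) is taken on, and because C4 carries no hydrogen it cannot epimerise afterwards, so this step fixes the only stereocentre of the target.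

Step 9
Reactants: 9 1-{8-[(dimethylamino)methyl]-5,7-dihydroxy-2,2-dimethyl-2H-chromen-6-yl}-2-methylpropan-1-one; 13 (4R)-3,5-dihydroxy-4-methyl-4-(3-methylbut-2-en-1-yl)-2-(2-methylpropanoyl)cyclohexa-2,5-dien-1-one
Product: 15 (4R)-6-{[5,7-dihydroxy-2,2-dimethyl-6-(2-methylpropanoyl)-2H-chromen-8-yl]methyl}-3,5-dihydroxy-4-methyl-4-(3-methylbut-2-en-1-yl)-2-(2-methylpropanoyl)cyclohexa-2,5-dien-1-one, via ortho-quinone methide 14 (not isolated)
Conditions: 9 (1.0 equiv), 13 (1.05 equiv), 1,4-dioxane, 70 °C, Ar, dark; aq citric acid
Reagents that add atoms: none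
Why: The acidic triketone 13 (a vinylogous carboxylic acid) protonates the benzylic amine of 9, and on warming the ammonium phenol loses dimethylamine by 1,4-elimination across C7–O/C8–CH2 to give the ortho-quinone methide 14, whose exocyclic methylene is attacked in a Michael fashion by C6 of the triketone enolate held next to it as the counter-ion, with rearomatisation of the benzopyran ring as the driving force. The closest known reaction type is the Mannich-base (ortho-quinone methide) coupling used to assemble methylene-bridged acylphloroglucinol dimers. No ring is closed in this step. No stereocentre is formed, and the quaternary C4 of 13 has no hydrogen and lies outside the reacting enol, so its (R) configuration should pass into 15 unchanged. The step needs C- over O-alkylation and cross- over homo-coupling: 13 has a single unsubstituted nucleophilic carbon, the aromatic ring of 9 is fully substituted and cannot act as a carbon nucleophile, and an O-adduct can re-ionise to 14 whereas the C-adduct is not expected to revert at this temperature. The prenyl and chromene double bonds are far less nucleophilic than the enolate and should not intercept 14 under these conditions.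

**Compound list**

1 | phloroglucinol (benzene-1,3,5-triol) | Oc1cc(O)cc(O)c1 | starting material
2 | 2-methyl-1-(2,4,6-trihydroxyphenyl)propan-1-one | CC(C)C(=O)c1c(O)cc(O)cc1O | intermediate
3 | 1-{2,6-dihydroxy-4-[(2-methylbut-3-yn-2-yl)oxy]phenyl}-2-methylpropan-1-one | CC(C)C(=O)c1c(O)cc(OC(C)(C)C#C)cc1O | intermediate
4 | 2-(2-methylpropanoyl)-5-[(2-methylbut-3-yn-2-yl)oxy]-1,3-phenylene diacetate | CC(C)C(=O)c1c(OC(C)=O)cc(OC(C)(C)C#C)cc1OC(C)=O | intermediate
5 | 5-hydroxy-4-(3-methylbuta-1,2-dien-1-yl)-2-(2-methylpropanoyl)-1,3-phenylene diacetate | CC(C)C(=O)c1c(OC(C)=O)cc(O)c(C=C=C(C)C)c1OC(C)=O | intermediate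
6 | 3,5-diacetoxy-4-(2-methylpropanoyl)-6-(3-methylbut-2-en-1-ylidene)cyclohexa-2,4-dien-1-one | CC(C)C(=O)C1=C(OC(C)=O)C(=CC=C(C)C)C(=O)C=C1OC(C)=O | intermediate
7 | 2,2-dimethyl-6-(2-methylpropanoyl)-2H-chromene-5,7-diyl diacetate | CC(C)C(=O)c1c(OC(C)=O)cc2OC(C)(C)C=Cc2c1OC(C)=O | intermediate
8 | 1-(5,7-dihydroxy-2,2-dimethyl-2H-chromen-6-yl)-2-methylpropan-1-one | CC(C)C(=O)c1c(O)cc2OC(C)(C)C=Cc2c1O | intermediate
9 | 1-{8-[(dimethylamino)methyl]-5,7-dihydroxy-2,2-dimethyl-2H-chromen-6-yl}-2-methylpropan-1-one | CC(C)C(=O)c1c(O)c(CN(C)C)c2OC(C)(C)C=Cc2c1O | intermediate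
10 | 2-methylbenzene-1,3,5-triol (2-methylphloroglucinol) | Cc1c(O)cc(O)cc1O | starting material
11 | 2-methyl-1-(2,4,6-trihydroxy-3-methylphenyl)propan-1-one | CC(C)C(=O)c1c(O)cc(O)c(C)c1O | intermediate
12 | rac-3,5-dihydroxy-4-methyl-4-(3-methylbut-2-en-1-yl)-2-(2-methylpropanoyl)cyclohexa-2,5-dien-1-one | CC(C)=CCC1(C)C(O)=CC(=O)C(C(=O)C(C)C)=C1O | intermediate
13 | (4R)-3,5-dihydroxy-4-methyl-4-(3-methylbut-2-en-1-yl)-2-(2-methylpropanoyl)cyclohexa-2,5-dien-1-one | CC(C)=CC[C@]1(C)C(O)=CC(=O)C(C(=O)C(C)C)=C1O | intermediate
14 | 5-hydroxy-2,2-dimethyl-8-methylidene-6-(2-methylpropanoyl)-2H-chromen-7(8H)-one | CC(C)C(=O)C1=C(O)C2=C(OC(C)(C)C=C2)C(=C)C1=O | intermediate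
15 | (4R)-6-{[5,7-dihydroxy-2,2-dimethyl-6-(2-methylpropanoyl)-2H-chromen-8-yl]methyl}-3,5-dihydroxy-4-methyl-4-(3-methylbut-2-en-1-yl)-2-(2-methylpropanoyl)cyclohexa-2,5-dien-1-one | CC(C)=CC[C@]1(C)C(O)=C(Cc2c(O)c(C(=O)C(C)C)c(O)c3c2OC(C)(C)C=C3)C(=O)C(C(=O)C(C)C)=C1O | target

**Totals**

Total step count: 9. Longest linear sequence: 6 steps (steps 1, 2, 3, 4, 5, 9).

**Steps most likely to fail**

Step 7. Alkylation may take place at the unsubstituted ring carbon (giving an aromatic product that alkylates again) or on oxygen instead of at the methyl-bearing carbon. The fallback reverses the order of the two C-alkylations. It sets out from 2: C-prenylation with prenyl bromide in cold aqueous KOH should give 2-methyl-1-[2,4,6-trihydroxy-3-(3-methylbut-2-en-1-yl)phenyl]propan-1-one F1. Dearomatising C-methylation of F1 with MeI and NaOMe in MeOH at 0 °C is then expected at the prenyl-bearing carbon, because the small electrophile prefers the more electron-rich substituted position, as in the gem-dimethylation that gives acylfilicinic acids. The fallback comes back to the route at 12; compounds 10 and 11 are not needed.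

Step 9. The methylene group may be exchanged by retro-Michael cleavage and re-addition, which would scramble the halves into symmetrical dimers, or the quinone methide may be consumed by cycloaddition or amine re-addition before the enolate captures it. The fallback joins the same two carbons by condensation and reduction instead of by conjugate addition. It sets out from 8: Vilsmeier–Haack formylation (POCl3, DMF, MeCN, 0 °C → rt, then aq NaOAc) at the only free ring position should give 5,7-dihydroxy-2,2-dimethyl-6-(2-methylpropanoyl)-2H-chromene-8-carbaldehyde F2. F2 and 13 are then combined with L-proline (catalytic) and Hantzsch ester in CH2Cl2 at rt; Knoevenagel condensation gives (4S)-6-{[5,7-dihydroxy-2,2-dimethyl-6-(2-methylpropanoyl)-2H-chromen-8-yl]methylidene}-3-hydroxy-4-methyl-4-(3-methylbut-2-en-1-yl)-2-(2-methylpropanoyl)cyclohex-2-ene-1,5-dione F3. F3 has the same spatial arrangement at the quaternary carbon as 13; the descriptor changes only through the CIP ranking. It is reduced in the flask by hydride transfer, and the fallback comes back to the route at 15; compound 9 is bypassed.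

Step 2. The tertiary propargyl electrophile may alkylate the electron-rich ring at carbon, or more than one hydroxyl may be etherified. The fallback abandons the ether/Claisen sequence. It sets out from 2: condensation with 3-methylbut-2-enal (ethylenediammonium diacetate catalyst, toluene, reflux; Knoevenagel condensation followed by oxa-6π electrocyclisation) should give 8 directly. Ring closure on the oxygen ortho to the ketone is expected to compete and to give 1-(5,7-dihydroxy-2,2-dimethyl-2H-chromen-8-yl)-2-methylpropan-1-one F4, which has to be removed by chromatography. The fallback comes back to the route at 8; compounds 3 to 7 are bypassed, at the price of the regiocontrol that the acetate-capped route provides.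

**Further compounds**

F1 | step 7 | 2-methyl-1-[2,4,6-trihydroxy-3-(3-methylbut-2-en-1-yl)phenyl]propan-1-one | CC(C)C(=O)c1c(O)cc(O)c(CC=C(C)C)c1O
F2 | step 9 | 5,7-dihydroxy-2,2-dimethyl-6-(2-methylpropanoyl)-2H-chromene-8-carbaldehyde | CC(C)C(=O)c1c(O)c(C=O)c2OC(C)(C)C=Cc2c1O
F3 | step 9 | (4S)-6-{[5,7-dihydroxy-2,2-dimethyl-6-(2-methylpropanoyl)-2H-chromen-8-yl]methylidene}-3-hydroxy-4-methyl-4-(3-methylbut-2-en-1-yl)-2-(2-methylpropanoyl)cyclohex-2-ene-1,5-dione | CC(C)=CC[C@]1(C)C(=O)C(=Cc2c(O)c(C(=O)C(C)C)c(O)c3c2OC(C)(C)C=C3)C(=O)C(C(=O)C(C)C)=C1O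
F4 | step 2 | 1-(5,7-dihydroxy-2,2-dimethyl-2H-chromen-8-yl)-2-methylpropan-1-one | CC(C)C(=O)c1c(O)cc(O)c2C=CC(C)(C)Oc12
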